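**Plan**

- Retrosynthesis cuts three bonds: (a) the C(sp2)–C(sp2) bond between C2 of the cyclopentene (ring B) and C2′ of the heptadienyl chain; (b) the bond from the bridging CH2 to C2 of the cyclohexane ring (ring A); (c) the bond from ring-B C1 to that CH2.
- Enabling feature: bond (a) is the central bond of a 1,3-diene, so both ends are sp2 carbons. Ring-B C2 is the carbonyl carbon of a 4-oxygenated cyclopent-2-enone whose C=C lies at C3–C4, so conjugate hydride addition gives the C2–C3 enol triflate regiospecifically; C2′ is a Z-bromoalkene carbon. The two C(sp2) electrophiles are united reductively under nickel/palladium/zinc.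
- Forward order: ring B by ring-closing metathesis of (R)-linalool; a bromomethylsilyl tether on the tertiary oxygen; enone; tethered enolate alkylation closes a temporary oxasilolane ring and installs the CH2; enol triflate; diene union; Tamao oxidation opens the temporary ring; iodide; B-alkyl Suzuki coupling attaches ring A as an iodo vinylogous ester; hydrolysis.
- Stereochemistry: the tertiary carbinol (ring-B C5) comes from (R)-linalool; the neighbouring methine (ring-B C1) is forced cis to the oxygen by the tether; the Z alkene comes from trans-hydroalumination of but-2-yn-1-ol and is carried through with retention; the methoxy carbon of ring A comes from a lipase kinetic resolution.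

Key step: step 9

**Remarks (assumptions)**

- The target is a 2-alkylcyclohexane-1,3-dione drawn as one enol tautomer; the tautomers are taken to interconvert, so making the dione makes the target.
- The lipase is assumed to acylate the R enantiomer of the racemic hydroxy enone faster (empirical rule for secondary alcohols, carbonyl carbon as the larger group), so the unreacted alcohol is S.
- Commercial (R)-(−)-linalool of high enantiomeric purity is assumed.

**Route**

Step 1
Reactants: 1 (R)-linalool
Product: 2 (1R)-1-methylcyclopent-2-en-1-ol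
Conditions: second-generation Grubbs catalyst RuCl2(H2IMes)(PCy3)(=CHPh) (0.5 mol%), CH2Cl2, 40 °C
Reagents that add atoms: none
Why: Ring-closing metathesis of the vinyl group onto the trisubstituted C6–C7 alkene should close ring B with loss of 2-methylpropene, and since the carbinol carbon is not involved its R configuration is carried over unchanged to become the tertiary carbinol stereocentre of the target.

Step 2
Reactants: 2 (1R)-1-methylcyclopent-2-en-1-ol
Product: 3 (bromomethyl)dimethyl{[(1R)-1-methylcyclopent-2-en-1-yl]oxy}silane
Conditions: BrCH2SiMe2Cl (1.2 equiv), Et3N, DMAP (10 mol%), CH2Cl2, 0 °C to rt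
Reagents that add atoms: (bromomethyl)chlorodimethylsilane, C[Si](C)(Cl)CBr
Why: DMAP-catalysed O-silylation of the tertiary alcohol should install a silyl ether that both masks the carbinol and carries the electrophilic CH2Br arm needed later as a tether.

Step 3
Reactants: 3 (bromomethyl)dimethyl{[(1R)-1-methylcyclopent-2-en-1-yl]oxy}silane
Product: 4 (4R)-4-{[(bromomethyl)dimethylsilyl]oxy}-4-methylcyclopent-2-en-1-one
Conditions: t-BuOOH (anhydrous, 5 equiv), dirhodium tetracaprolactamate Rh2(cap)4 (1 mol%), K2CO3, CH2Cl2, rt
Reagents that add atoms: tert-butyl hydroperoxide, CC(C)(C)OO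
Why: Radical allylic C–H oxidation should convert the only allylic methylene (C4) into the ketone, oxygen transfer to the other allyl terminus being blocked by the neighbouring quaternary carbon, and the buffered non-acidic medium should spare the silyl ether.

Step 4
Reactants: 4 (4R)-4-{[(bromomethyl)dimethylsilyl]oxy}-4-methylcyclopent-2-en-1-one
Product: 6 (3aS,6aS)-2,2,6a-trimethyl-3,3a-dihydro-2H-cyclopenta[d][1,2]oxasilol-4(6aH)-one, via potassium dienolate 5 (not isolated)
Conditions: KN(SiMe3)2 (1.05 equiv), THF (0.02 M), −78 °C to −20 °C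
Reagents that add atoms: none
Why: C5 is the only enolisable position of 4 (C4 is quaternary), so the base should give a single cross-conjugated dienolate whose carbon displaces bromide from the silicon-bound CH2 in a 5-exo-tet intramolecular enolate C-alkylation; as the electrophile hangs from the oxygen on the adjacent carbon, the new C–C bond can only form on the oxygen-bearing face, which sets the new methine stereocentre cis to the tertiary oxygen (cis-fused bicycle).

Step 5
Reactants: 6 (3aS,6aS)-2,2,6a-trimethyl-3,3a-dihydro-2H-cyclopenta[d][1,2]oxasilol-4(6aH)-one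
Product: 8 (3aS,6aS)-2,2,6a-trimethyl-3,3a,6,6a-tetrahydro-2H-cyclopenta[d][1,2]oxasilol-4-yl trifluoromethanesulfonate, via lithium enolate 7 (not isolated)
Conditions: LiBH(s-Bu)3 (1.1 equiv), THF, −78 °C; then PhNTf2, −78 °C to 0 °C
Reagents that add atoms: N-phenylbis(trifluoromethanesulfonimide), O=S(=O)(N(c1ccccc1)S(=O)(=O)C(F)(F)F)C(F)(F)F
Why: Conjugate hydride addition (trialkylborohydride 1,4-reduction) should give the enolate regiospecifically on the side remote from the ring-fusion carbon, and O-triflation (reductive enol triflate formation) should fix the ring double bond where the target has it without touching the two stereocentres.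

Step 6
Reactants: 9 but-2-yn-1-ol
Product: 11 (2Z)-3-bromobut-2-en-1-ol, via cyclic alkenylalanate 10 (not isolated)
Conditions: NaAlH2(OCH2CH2OMe)2 (1.5 equiv), THF, 0 °C to rt; then N-bromosuccinimide, −78 °C
Reagents that add atoms: N-bromosuccinimide, O=C1CCC(=O)N1Br
Why: Alkoxide-directed trans-hydroalumination of the propargylic alcohol should place aluminium on C3 cis to the CH2O group within a five-membered oxa-aluminacycle, and bromodealumination with retention should give the Z-bromoalkene.

Step 7
Reactants: 11 (2Z)-3-bromobut-2-en-1-ol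
Product: 12 (2Z)-1,3-dibromobut-2-ene
Conditions: CBr4, PPh3, CH2Cl2, 0 °C
Reagents that add atoms: tetrabromomethane, BrC(Br)(Br)Br
Why: Appel bromination (SN2 displacement of the alkoxyphosphonium salt) should convert the primary allylic alcohol into the bromide without affecting the alkenyl bromide or its geometry.

Step 8
Reactants: 12 (2Z)-1,3-dibromobut-2-ene; 13 (2-methylprop-1-en-1-yl)magnesium bromide
Product: 14 (2Z)-2-bromo-6-methylhepta-2,5-diene
Conditions: Li2CuCl4 (3 mol%), THF, −30 °C to 0 °C
Reagents that add atoms: none
Why: Copper-catalysed cross-coupling of the alkenyl Grignard reagent with the primary allylic bromide should give the skipped diene, the fully substituted γ-carbon disfavouring allylic transposition and the alkenyl carbon–bromine bond being inert at this temperature.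

Step 9
Reactants: 8 (3aS,6aS)-2,2,6a-trimethyl-3,3a,6,6a-tetrahydro-2H-cyclopenta[d][1,2]oxasilol-4-yl trifluoromethanesulfonate; 14 (2Z)-2-bromo-6-methylhepta-2,5-diene
Product: 15 (3aR,6aS)-2,2,6a-trimethyl-4-[(2Z)-6-methylhepta-2,5-dien-2-yl]-3,3a,6,6a-tetrahydro-2H-cyclopenta[d][1,2]oxasilole
Conditions: NiBr2(dme) (5 mol%), 5,5′-dimethyl-2,2′-bipyridine (5 mol%), PdCl2(dppp) (5 mol%), Zn dust (2 equiv), 14 (1.5 equiv), DMF, rt
Reagents that add atoms: none
Why: Zerovalent nickel (bipyridine-ligated, formed from NiBr2 and zinc) should insert selectively into the C(sp2)–Br bond of 14 and zerovalent palladium (dppp-ligated) into the C(sp2)–OTf bond of 8; the alkenyl group is then handed from nickel to palladium (directly or through an alkenylzinc species) and reductive elimination from the dialkenylpalladium forms the bond between ring-B C2 and chain C2′, zinc returning both metals to the zerovalent state. The closest known reaction type is the multimetallic nickel/palladium cross-electrophile coupling of bromoalkenes with enol triflates to give substituted 1,3-dienes. No ring is closed and no stereocentre is created; the two stereocentres of 8 are not epimerisable under these conditions. The step needs cross-coupling over homocoupling, which is secured by the two different leaving groups, each matched to one catalyst. It also needs retention of the Z geometry, which should hold because oxidative addition, transmetalation and reductive elimination at sp2 carbon all proceed with retention and no free alkenyl radical is formed. The silicon–oxygen ring, which masks the tertiary alcohol and carries the latent CH2OH group, is inert to zinc and to both catalysts.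

Step 10
Reactants: 15 (3aR,6aS)-2,2,6a-trimethyl-4-[(2Z)-6-methylhepta-2,5-dien-2-yl]-3,3a,6,6a-tetrahydro-2H-cyclopenta[d][1,2]oxasilole
Product: 16 (1S,2S)-2-(hydroxymethyl)-1-methyl-3-[(2Z)-6-methylhepta-2,5-dien-2-yl]cyclopent-3-en-1-ol
Conditions: H2O2 (30% aq.), KF, KHCO3, THF–MeOH, rt
Reagents that add atoms: hydrogen peroxide, OO
Why: Tamao–Fleming oxidation (peroxide attack at fluoride-activated silicon and 1,2-shift of the CH2 group from silicon to oxygen) should open the temporary ring to the primary alcohol and free the tertiary alcohol, the unactivated alkenes being inert to basic hydrogen peroxide.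

Step 11
Reactants: 16 (1S,2S)-2-(hydroxymethyl)-1-methyl-3-[(2Z)-6-methylhepta-2,5-dien-2-yl]cyclopent-3-en-1-ol
Product: 17 (1S,2R)-2-(iodomethyl)-1-methyl-3-[(2Z)-6-methylhepta-2,5-dien-2-yl]cyclopent-3-en-1-ol
Conditions: I2, PPh3, imidazole, CH2Cl2, 0 °C
Reagents that add atoms: iodine, II
Why: Appel-type iodination should be selective for the primary alcohol because the hindered tertiary alcohol does not form a displaceable alkoxyphosphonium salt under these conditions.

Step 12
Reactants: 18 3-methoxycyclohex-2-en-1-one
Product: 20 rac-6-hydroxy-3-methoxycyclohex-2-en-1-one, via potassium enolate 19 (not isolated)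
Conditions: KN(SiMe3)2, THF, −78 °C; then racemic 3-phenyl-2-(phenylsulfonyl)oxaziridine, −78 °C; aqueous work-up
Reagents that add atoms: 3-phenyl-2-(phenylsulfonyl)oxaziridine, O=S(=O)(c1ccccc1)N1OC1c1ccccc1
Why: Kinetic deprotonation of the vinylogous ester occurs at the α′-carbon C6 and the enolate should be hydroxylated there by oxygen transfer from the N-sulfonyloxaziridine, giving the racemic α′-hydroxy enone.

Step 13
Reactants: 20 rac-6-hydroxy-3-methoxycyclohex-2-en-1-one
Product: 21 (6S)-6-hydroxy-3-methoxycyclohex-2-en-1-one
Conditions: Amano lipase PS (Burkholderia cepacia lipase), vinyl acetate, t-BuOMe, 30 °C, stopped at about 55% conversion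
Reagents that add atoms: none
Why: Lipase-catalysed transesterification (enzymatic kinetic resolution of a secondary alcohol) should acylate the R-alcohol and leave the S-alcohol, which is separated from the R-acetate by chromatography; the sense of enantioselection is the assumption stated above.

Step 14
Reactants: 21 (6S)-6-hydroxy-3-methoxycyclohex-2-en-1-one
Product: 22 (6S)-3,6-dimethoxycyclohex-2-en-1-one
Conditions: MeI (10 equiv), Ag2O (3 equiv), 4 Å molecular sieves, MeCN, rt, dark
Reagents that add atoms: iodomethane, CI
Why: Silver-oxide-promoted O-methylation runs without a soluble base, so the stereocentre next to the ketone should not be enolised.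

Step 15
Reactants: 22 (6S)-3,6-dimethoxycyclohex-2-en-1-one
Product: 23 (6S)-2-iodo-3,6-dimethoxycyclohex-2-en-1-one
Conditions: N-iodosuccinimide (1.1 equiv), MeCN, 0 °C to rt, dark
Reagents that add atoms: N-iodosuccinimide, O=C1CCC(=O)N1I
Why: The β-methoxy enone is an enol ether, so electrophilic iodination should take place at its nucleophilic α-carbon C2, and loss of the proton restores the vinylogous ester as the α-iodo enone.

Step 16
Reactants: 17 (1S,2R)-2-(iodomethyl)-1-methyl-3-[(2Z)-6-methylhepta-2,5-dien-2-yl]cyclopent-3-en-1-ol; 23 (6S)-2-iodo-3,6-dimethoxycyclohex-2-en-1-one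
Product: 26 (6S)-2-{[(1R,5S)-5-hydroxy-5-methyl-2-[(2Z)-6-methylhepta-2,5-dien-2-yl]cyclopent-2-en-1-yl]methyl}-3,6-dimethoxycyclohex-2-en-1-one, via dilithio alkoxide alkyllithium 24 (not isolated), via lithium alkyl(methoxy)borate 25 (not isolated)
Conditions: t-BuLi (3.1 equiv), Et2O, −78 °C; B-methoxy-9-BBN, THF, −78 °C to rt; then 23, PdCl2(dppf) (5 mol%), AsPh3, K3PO4 (3 M aq.), DMF, rt
Reagents that add atoms: none
Why: The first equivalent of t-BuLi should convert the tertiary alcohol into its lithium alkoxide and the next two effect iodine–lithium exchange; the primary alkyllithium is trapped by B-methoxy-9-BBN as a borate that transfers its primary alkyl group to palladium after oxidative addition of the α-iodo enone (B-alkyl Suzuki–Miyaura coupling), no stereocentre being involved.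

Step 17
Reactants: 26 (6S)-2-{[(1R,5S)-5-hydroxy-5-methyl-2-[(2Z)-6-methylhepta-2,5-dien-2-yl]cyclopent-2-en-1-yl]methyl}-3,6-dimethoxycyclohex-2-en-1-one
Product: 27 (4S)-3-hydroxy-2-{[(1R,5S)-5-hydroxy-5-methyl-2-[(2Z)-6-methylhepta-2,5-dien-2-yl]cyclopent-2-en-1-yl]methyl}-4-methoxycyclohex-2-en-1-one
Conditions: 1 M aq. HCl, THF, 0 °C to rt
Reagents that add atoms: water, O
Why: Acid hydrolysis of the vinylogous methyl ester (protonation at the carbonyl oxygen, addition of water at C3, loss of methanol) should unveil the 2-alkylcyclohexane-1,3-dione, drawn as the enol tautomer of the target, dilute acid in a water-rich medium being chosen so that water rather than the tertiary hydroxyl group intercepts the activated enol ether.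

**Compound list**

1 | (R)-linalool, (3R)-3,7-dimethylocta-1,6-dien-3-ol | C=C[C@](C)(O)CCC=C(C)C | starting material
2 | (1R)-1-methylcyclopent-2-en-1-ol | C[C@]1(O)C=CCC1 | intermediate
3 | (bromomethyl)dimethyl{[(1R)-1-methylcyclopent-2-en-1-yl]oxy}silane | C[C@]1(O[Si](C)(C)CBr)C=CCC1 | intermediate
4 | (4R)-4-{[(bromomethyl)dimethylsilyl]oxy}-4-methylcyclopent-2-en-1-one | C[C@]1(O[Si](C)(C)CBr)C=CC(=O)C1 | intermediate
5 | potassium dienolate of 4 (C5 enolate, formed in the flask) | C[C@]1(O[Si](C)(C)CBr)C=CC([O-])=C1.[K+] | intermediate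
6 | (3aS,6aS)-2,2,6a-trimethyl-3,3a-dihydro-2H-cyclopenta[d][1,2]oxasilol-4(6aH)-one (cis-fused) | C[C@@]12O[Si](C)(C)C[C@@H]1C(=O)C=C2 | intermediate
7 | lithium enolate from conjugate reduction of 6 (formed in the flask) | C[C@@]12O[Si](C)(C)C[C@@H]1C([O-])=CC2.[Li+] | intermediate
8 | (3aS,6aS)-2,2,6a-trimethyl-3,3a,6,6a-tetrahydro-2H-cyclopenta[d][1,2]oxasilol-4-yl trifluoromethanesulfonate | C[C@@]12O[Si](C)(C)C[C@@H]1C(OS(=O)(=O)C(F)(F)F)=CC2 | intermediate
9 | but-2-yn-1-ol | CC#CCO | starting material
10 | sodium cyclic alkenylalanate (aluminium on C3, tied to the oxygen; formed in the flask) | CC1=CCO[Al-]1(OCCOC)OCCOC.[Na+] | intermediate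
11 | (2Z)-3-bromobut-2-en-1-ol | C/C(Br)=C/CO | intermediate
12 | (2Z)-1,3-dibromobut-2-ene | C/C(Br)=C/CBr | intermediate
13 | (2-methylprop-1-en-1-yl)magnesium bromide | CC(C)=C[Mg]Br | starting material
14 | (2Z)-2-bromo-6-methylhepta-2,5-diene | C/C(Br)=C/CC=C(C)C | intermediate
15 | (3aR,6aS)-2,2,6a-trimethyl-4-[(2Z)-6-methylhepta-2,5-dien-2-yl]-3,3a,6,6a-tetrahydro-2H-cyclopenta[d][1,2]oxasilole | C[C@@]12O[Si](C)(C)C[C@@H]1C(/C(C)=C\CC=C(C)C)=CC2 | intermediate
16 | (1S,2S)-2-(hydroxymethyl)-1-methyl-3-[(2Z)-6-methylhepta-2,5-dien-2-yl]cyclopent-3-en-1-ol | C[C@]1(O)CC=C(/C(C)=C\CC=C(C)C)[C@H]1CO | intermediate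
17 | (1S,2R)-2-(iodomethyl)-1-methyl-3-[(2Z)-6-methylhepta-2,5-dien-2-yl]cyclopent-3-en-1-ol | C[C@]1(O)CC=C(/C(C)=C\CC=C(C)C)[C@H]1CI | intermediate
18 | 3-methoxycyclohex-2-en-1-one | COC1=CC(=O)CCC1 | starting material
19 | potassium enolate of 18 (C6 enolate, formed in the flask) | COC1=CC([O-])=CCC1.[K+] | intermediate
20 | rac-6-hydroxy-3-methoxycyclohex-2-en-1-one | COC1=CC(=O)C(O)CC1 | intermediate
21 | (6S)-6-hydroxy-3-methoxycyclohex-2-en-1-one | O[C@H]1CCC(OC)=CC1=O | intermediate
22 | (6S)-3,6-dimethoxycyclohex-2-en-1-one | CO[C@H]1CCC(OC)=CC1=O | intermediate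
23 | (6S)-2-iodo-3,6-dimethoxycyclohex-2-en-1-one | CO[C@H]1CCC(OC)=C(I)C1=O | intermediate
24 | dilithio species from 17 (lithium tertiary alkoxide, primary alkyllithium; formed in the flask) | C[C@]1(O[Li])CC=C(/C(C)=C\CC=C(C)C)[C@H]1C[Li] | intermediate
25 | lithium B-alkyl-B-methoxy-9-borabicyclo[3.3.1]nonane borate of 24 (formed in the flask) | C[C@]1(O[Li])CC=C(/C(C)=C\CC=C(C)C)[C@H]1C[B-]1(OC)C2CCCC1CCC2.[Li+] | intermediate
26 | (6S)-2-{[(1R,5S)-5-hydroxy-5-methyl-2-[(2Z)-6-methylhepta-2,5-dien-2-yl]cyclopent-2-en-1-yl]methyl}-3,6-dimethoxycyclohex-2-en-1-one | CO[C@H]1CCC(OC)=C(C[C@@H]2C(/C(C)=C\CC=C(C)C)=CC[C@]2(C)O)C1=O | intermediate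
27 | (4S)-3-hydroxy-2-{[(1R,5S)-5-hydroxy-5-methyl-2-[(2Z)-6-methylhepta-2,5-dien-2-yl]cyclopent-2-en-1-yl]methyl}-4-methoxycyclohex-2-en-1-one | CO[C@H]1CCC(=O)C(C[C@@H]2C(/C(C)=C\CC=C(C)C)=CC[C@]2(C)O)=C1O | target

**Totals**

Total step count: 17. Longest linear sequence: 10 steps (steps 1, 2, 3, 4, 5, 9, 10, 11, 16, 17).

**Steps most likely to fail, each with a fallback**

Step 4. The ring closure may be outrun by intermolecular Michael addition of the dienolate to unreacted enone, or by transfer of silicon to the enolate oxygen. The fallback sets out from 4 and comes back at 6. The silyl ether of 4 is cleaved (AcOH, aq. THF) to (4R)-4-hydroxy-4-methylcyclopent-2-en-1-one F1. Its dianion (LiN(i-Pr)2, 2.2 equiv, THF, −78 °C) is alkylated intermolecularly at C5 with (iodomethyl)dimethyl(propan-2-yloxy)silane to give (4S)-4-hydroxy-4-methyl-5-{[dimethyl(propan-2-yloxy)silyl]methyl}cyclopent-2-en-1-one F2 as both C5 epimers. PPTS in toluene then exchanges the isopropoxy group on silicon for the tertiary hydroxyl group, which only the cis epimer can do, and catalytic DBU equilibrates C5 of the trans epimer through the enolate, so the material should converge on 6.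

Step 9. Homocoupling of either partner, or Z-to-E leakage through reversible isomerisation at the alkenylnickel stage, may erode the union. The fallback sets out from 14 and comes back at 15. Bromine–lithium exchange (t-BuLi, 2 equiv, Et2O, −78 °C) should give, with retention, [(2E)-6-methylhepta-2,5-dien-2-yl]lithium F3 (the descriptor changes only because lithium ranks below carbon). ZnBr2 converts it into bromo[(2Z)-6-methylhepta-2,5-dien-2-yl]zinc F4, and a conventional Negishi coupling with 8 (Pd(PPh3)4, THF, rt) should give 15.

Step 5. Direct 1,2-reduction of the carbonyl group may compete with conjugate addition, because the β-carbon is flanked by the quaternary carbon. The fallback sets out from 6 and comes back at 7, and so at 8. Hydrogenation of the enone C=C (H2, Pd/C, EtOAc) gives (3aS,6aS)-2,2,6a-trimethyltetrahydro-2H-cyclopenta[d][1,2]oxasilol-4(3H)-one F5. Kinetic deprotonation with LiN(i-Pr)2 at −78 °C should take place at the CH2 group and not at the ring-fusion methine, giving the same lithium enolate 7, which is triflated with PhNTf2 as in the main route.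

**Further compounds**

F1 | step 4 | (4R)-4-hydroxy-4-methylcyclopent-2-en-1-one | C[C@]1(O)C=CC(=O)C1
F2 | step 4 | (4S)-4-hydroxy-4-methyl-5-{[dimethyl(propan-2-yloxy)silyl]methyl}cyclopent-2-en-1-one (both C5 epimers) | C[C@]1(O)C=CC(=O)C1C[Si](C)(C)OC(C)C
F3 | step 9 | [(2E)-6-methylhepta-2,5-dien-2-yl]lithium (lithium cis to the CH2 group) | C/C([Li])=C/CC=C(C)C
F4 | step 9 | bromo[(2Z)-6-methylhepta-2,5-dien-2-yl]zinc | C/C([Zn]Br)=C/CC=C(C)C
F5 | step 5 | (3aS,6aS)-2,2,6a-trimethyltetrahydro-2H-cyclopenta[d][1,2]oxasilol-4(3H)-one | C[C@@]12O[Si](C)(C)C[C@@H]1C(=O)CC2
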